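- The target climbs through both earlier runs, within their scatter, so I ask whether to count it as concentration gained per minute or as percent of charge.

| flask | solid substrate | partner | remark | time |
|---|---|---|---|---|
| teal | 0.14 M | 1 equiv | run made earlier |  |
| green | 0.21 M | 1 equiv | run made earlier |  |
| flask | 0.28 M | 1.00 equiv |  | 40 min |

- teal (time / min: target / %, dissolved substrate / %): 2.50: 2, 0; 5.00: 9, 2; 10.0: 12, 0; 15.0: 12, 1; 30.0: 22, 0
- green (time / min: target / %, dissolved substrate / %): 2.50: 4, 0; 5.00: 1, 1; 10.0: 5, 0; 15.0: 14, 0; 30.0: 17, 2

(each reading ± 2 percentage points)

1. the target standing at 40 min, as a percentage of the solid substrate charged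
2. concentration of dissolved substrate in solution at 40 min, in percent of saturation

- solid, in amounts per volume of the solution: solid substrate
- at the start none of the solid substrate is in solution
- dissolved substrate means what is dissolved; the solid is not counted in it

- Solid substrate, first end: suppose percent holds whatever the charge. Teal shows 22% and green 17% at 30.0 min, and their mean stretched to 40 min gives 26.0%.
- Solid substrate, second end: suppose concentration gained per minute holds instead. Teal gives 1.03 mM/min and green 1.19 mM/min. These differ by a factor of 1.16, the percents by 1.29, and each is a single reading with its scatter.
- I join the ends on the second. Green's last reading has dissolved substrate at 2%, less than its 17% of target. So I suppose that dissolving is the rate-limiting step in these runs.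
- I call the mean of those two rates the feed, the target gained per litre per minute: 1.11 mM/min.
- Time: I let the feed run straight to 40 min, so I reckon this flask at 0.28 M at 15.8%.
- Partner: both runs used 1 equiv, so the equivalents are not varied between them. Their readings give no figure for saturation, and I commit to no number for it.
- The forecast says 18% and 50%, with this caution: “Saturation is not identifiable from these runs”.
- The flask gives 16.5% of target, against my 15.8% and the forecast's 18%, and 4.00% of saturation, 46 percentage points below the forecast.

    solid substrate ⇌ dissolved substrate, rate k1*(cs1 - [dissolved substrate]) while solid is left; crystals form when [dissolved substrate] > cs1 (solubility = 0.110 M, k = 2.60 × 10⁻⁴ /s)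
    dissolved substrate + partner → target (k = 0.160 /M/s)
    dissolved substrate + target → side product (k = 0.0510 /M/s)
    partner → decomposed reagent (k = 7.90 × 10⁻⁴ /s)

- The neighbouring flask holds 0.17 M of solid substrate, and the feed reckons 26.1% of target for it. That flask stands at 20.9% of target and 14.0% of side product after 40.0 min. Each side product holds two units, one of them taken from target, so the target made there comes to 27.9%.

The readings were computed for an exercise, and the scatter is random.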